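## Retrosynthetic overview
1. Both CH2OH groups of the target come from hydride removal of two oxazolidinone auxiliaries from a C2-symmetric (2R,3R)-2,3-dibenzylsuccinyl bis-imide.
2. The two free 4-OH groups come from the central OMe of 3,4,5-trimethoxyphenyl rings. Methyl serves as the phenol protecting group and is removed regioselectively before the reduction.
3. The key disconnection is the central C8–C8' bond between two α-carbonyl carbons. One imide enolate is converted into a trivalent-iodine enolonium equivalent and attacked by a second enolate, which builds the whole skeleton and sets both stereocentres in one step.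
4. The monomeric imide comes from 3-(3,4,5-trimethoxyphenyl)propanoic acid and (S)-4-isopropyloxazolidin-2-one.
5. No ring is formed. Both arenes and the recoverable oxazolidinone rings are bought.

Assumption: the SMILES is read as (2R,3R), the (−)-secoisolariciresinol series, and LiN(iPr)2 and BCl3 are used as purchased solutions.

## Route

Step 1
Reactants: 1 3-(3,4,5-trimethoxyphenyl)propanoic acid; 2 (4S)-4-isopropyl-1,3-oxazolidin-2-one
Product: 4 (4S)-4-isopropyl-3-[3-(3,4,5-trimethoxyphenyl)propanoyl]-1,3-oxazolidin-2-one, via mixed pivalic anhydride 3 (not isolated)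
Conditions: PivCl (1.05 equiv), Et3N (2.5 equiv), THF, −20 → 0 °C; then LiCl (1.1 equiv), 2 (1.0 equiv), 0 °C → rt
Reagents that add atoms: pivaloyl chloride, CC(C)(C)C(=O)Cl (its atoms are held only by 3, none remains in 4)
Why: This is a mixed-anhydride N-acylation of an Evans oxazolidinone, in which the carboxylate and PivCl give 3 and the LiCl-activated N–H of 2 is acylated at the unhindered carbonyl because tert-butyl shields the other one, leaving C4 of 2 untouched.

Step 2
Reactants: 4 (4S)-4-isopropyl-3-[3-(3,4,5-trimethoxyphenyl)propanoyl]-1,3-oxazolidin-2-one (two molecules)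
Product: 7 (4S,4'S)-3,3'-[(2R,3R)-2,3-bis(3,4,5-trimethoxybenzyl)butanedioyl]bis(4-isopropyl-1,3-oxazolidin-2-one), via lithium Z-enolate 5 (not isolated), via O-iodanyl enolonium equivalent 6 (not isolated)
Conditions: LiN(iPr)2 (1.05 equiv), THF, −78 °C, 1 h; PhI(OAc)2 (0.5 equiv, in CH2Cl2), −78 °C → rt; chromatography, then crystallisation of the C2-symmetric isomer
Reagents that add atoms: LiN(iPr)2, [Li]N(C(C)C)C(C)C (Li held only by 5); (diacetoxyiodo)benzene, CC(=O)OI(OC(C)=O)c1ccccc1 (PhI(OAc) held only by 6); none of these atoms remains in 7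
Why: This is a hypervalent-iodine oxidative enolate homocoupling on an Evans imide, in which ligand exchange on trivalent iodine turns half of the chelated Z-enolate 5 into 6, whose α-carbon is now electrophilic and is attacked by the remaining 5 with reductive loss of PhI, and because in both partners the (4S)-isopropyl group blocks the same face of the planar imide (held syn by Li or by the Lewis-acidic iodine) the bond forms anti to isopropyl at each α-carbon to give the (2R,3R) dimer, with minor (R,S)/(S,S) diastereomers separated here so that only one enantiomeric series goes forward.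

Step 3
Reactants: 7 (4S,4'S)-3,3'-[(2R,3R)-2,3-bis(3,4,5-trimethoxybenzyl)butanedioyl]bis(4-isopropyl-1,3-oxazolidin-2-one)
Product: 9 (4S,4'S)-3,3'-[(2R,3R)-2,3-bis(4-hydroxy-3,5-dimethoxybenzyl)butanedioyl]bis(4-isopropyl-1,3-oxazolidin-2-one), via bis(aryloxydichloroborane) 8 (not isolated)
Conditions: BCl3 (1 M in CH2Cl2, 6 equiv), CH2Cl2, −10 °C → rt, monitored; then ice/H2O
Reagents that add atoms: boron trichloride, ClB(Cl)Cl (BCl2 held only by 8, nothing remains in 9)
Why: This is a regioselective Lewis-acid aryl methyl ether cleavage, in which the flanked central methoxy of a 1,2,3-trimethoxyarene is twisted out of conjugation and is therefore the most Lewis-basic and most strained oxygen, so BCl3 binds there and chloride removes its methyl by SN2 to give 8 (hydrolysed on work-up), while the in-plane outer methoxy groups, the imides and the two α-stereocentres (no base present) survive, the same selectivity used for 4'-O-demethylation of podophyllotoxin-type rings.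

Step 4
Reactants: 9 (4S,4'S)-3,3'-[(2R,3R)-2,3-bis(4-hydroxy-3,5-dimethoxybenzyl)butanedioyl]bis(4-isopropyl-1,3-oxazolidin-2-one)
Product: 10 (2R,3R)-2,3-bis(4-hydroxy-3,5-dimethoxybenzyl)butane-1,4-diol (5,5'-dimethoxysecoisolariciresinol)
Conditions: LiAlH4 (5 equiv), THF, 0 °C → rt; aq. potassium sodium tartrate, pH adjusted to about 5, EtOAc extraction
Reagents that add atoms: none
Why: This is a reductive cleavage of Evans N-acyl oxazolidinones, in which after deprotonation of the two phenols hydride adds to the more electrophilic exocyclic carbonyls, the adducts expel the oxazolidinone anion and the aldehydes are reduced faster than they enolise, so both centres are retained (still R, because CH2OH keeps the CIP rank of the acyl group) and 2 is recovered.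

## Compound list
1 | 3-(3,4,5-trimethoxyphenyl)propanoic acid | COc1cc(CCC(=O)O)cc(OC)c1OC | starting material
2 | (4S)-4-isopropyl-1,3-oxazolidin-2-one | CC(C)[C@H]1COC(=O)N1 | starting material
3 | 3-(3,4,5-trimethoxyphenyl)propanoic pivalic anhydride | COc1cc(CCC(=O)OC(=O)C(C)(C)C)cc(OC)c1OC | intermediate
4 | (4S)-4-isopropyl-3-[3-(3,4,5-trimethoxyphenyl)propanoyl]-1,3-oxazolidin-2-one | COc1cc(CCC(=O)N2[C@@H](C(C)C)COC2=O)cc(OC)c1OC | intermediate
5 | lithium (Z)-enolate of 4 | COc1cc(C/C=C(\O[Li])N2[C@@H](C(C)C)COC2=O)cc(OC)c1OC | intermediate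
6 | (Z)-O-[acetoxy(phenyl)-λ3-iodanyl] enolate of 4 (enolonium equivalent, drawn O-bound) | COc1cc(C/C=C(\OI(OC(C)=O)c2ccccc2)N2[C@@H](C(C)C)COC2=O)cc(OC)c1OC | intermediate
7 | (4S,4'S)-3,3'-[(2R,3R)-2,3-bis(3,4,5-trimethoxybenzyl)butanedioyl]bis(4-isopropyl-1,3-oxazolidin-2-one) | COc1cc(C[C@@H](C(=O)N2[C@@H](C(C)C)COC2=O)[C@H](C(=O)N2[C@@H](C(C)C)COC2=O)Cc2cc(OC)c(OC)c(OC)c2)cc(OC)c1OC | intermediate
8 | bis(4-O-dichloroboryl) derivative of 9 | COc1cc(C[C@@H](C(=O)N2[C@@H](C(C)C)COC2=O)[C@H](C(=O)N2[C@@H](C(C)C)COC2=O)Cc2cc(OC)c(OB(Cl)Cl)c(OC)c2)cc(OC)c1OB(Cl)Cl | intermediate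
9 | (4S,4'S)-3,3'-[(2R,3R)-2,3-bis(4-hydroxy-3,5-dimethoxybenzyl)butanedioyl]bis(4-isopropyl-1,3-oxazolidin-2-one) | COc1cc(C[C@@H](C(=O)N2[C@@H](C(C)C)COC2=O)[C@H](C(=O)N2[C@@H](C(C)C)COC2=O)Cc2cc(OC)c(O)c(OC)c2)cc(OC)c1O | intermediate
10 | (2R,3R)-2,3-bis(4-hydroxy-3,5-dimethoxybenzyl)butane-1,4-diol | COc1cc(C[C@@H](CO)[C@H](CO)Cc2cc(OC)c(O)c(OC)c2)cc(OC)c1O | target

## Totals and risks
Total step count: 4. Longest linear sequence: 4 (1 → 4 → 7 → 9 → 10).

**Step 2 (highest risk).**
- Risk: enolonium equivalent 6 can be intercepted by acetate to give the α-acetoxy imide, or quenched by proton transfer. The unsymmetrical (R,S) dimer also lowers the yield of 7.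
- Fallback: it sets out from 4 and comes back at 10, building the succinate stepwise instead of by dimerisation.
  - The enolate of 4 (NaN(SiMe3)2, THF, −78 °C) is alkylated with tert-butyl bromoacetate, here the electrophilic α-carbonyl carbon, anti to the isopropyl group. This gives tert-butyl (3R)-succinate imide F1.
  - LiBH4 (THF, 0 °C) removes the auxiliary to give hydroxy ester F2.
  - CF3CO2H in CH2Cl2 closes F2 to (4R)-benzyl lactone F3.
  - LiN(SiMe3)2 and 3,4,5-trimethoxybenzyl bromide alkylate the lactone enolate anti to the C4 substituent, giving trans-(3R,4R)-dibenzyl lactone F4.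
  - BCl3 as in step 3 gives bisphenol lactone F5, and LiAlH4 opens F5 to 10.

**Step 3.**
- Risk: two rings must each lose exactly one methyl. Under-reaction gives the mono-phenol. Over-reaction gives catechols, formed through chelation of the new aryloxyborane to a neighbouring OMe.
- Fallback: it sets out from 2 and comes back at 9, replacing late demethylation by a benzyl ether carried from the start.
  - Commercial syringaldehyde is benzylated (BnBr, K2CO3, DMF) to 4-benzyloxy-3,5-dimethoxybenzaldehyde F6.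
  - F6 is heated with Meldrum's acid in HCO2H/Et3N, which effects Knoevenagel condensation, transfer hydrogenation, hydrolysis and decarboxylation in one pot. The product is 3-(4-benzyloxy-3,5-dimethoxyphenyl)propanoic acid F7.
  - F7 is attached to 2 as in step 1 to give benzyl-protected imide F8.
  - F8 is dimerised as in step 2 to benzyl-protected (2R,3R) dimer F9.
  - H2 over Pd/C (EtOAc/EtOH) then delivers 9.

**Step 4.**
- Risk: the α-branched, hindered bis-imide may suffer hydride attack at the ring carbamate carbonyl, which opens the auxiliary. The aluminium phenoxides may also precipitate and stall the reduction.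
- Fallback: it sets out from 9 and comes back at 10, separating auxiliary removal from reduction.
  - LiOH/H2O2 (THF/H2O, 0 °C, Na2SO3 quench) cleaves only the exocyclic acyl bond to give (2R,3R)-succinic diacid F10. Alkyl-substituted syringyl phenols lack a conjugated carbonyl and are inert to cold alkaline peroxide.
  - BH3·SMe2 (THF, 0 °C → rt, MeOH quench) reduces F10 to 10.

## Further compounds
F1 | step 2 | tert-butyl (3R)-4-[(4S)-4-isopropyl-2-oxo-1,3-oxazolidin-3-yl]-4-oxo-3-(3,4,5-trimethoxybenzyl)butanoate | COc1cc(C[C@@H](C(=O)N2[C@@H](C(C)C)COC2=O)CC(=O)OC(C)(C)C)cc(OC)c1OC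
F2 | step 2 | tert-butyl (3R)-4-hydroxy-3-(3,4,5-trimethoxybenzyl)butanoate | COc1cc(C[C@@H](CO)CC(=O)OC(C)(C)C)cc(OC)c1OC
F3 | step 2 | (4R)-4-(3,4,5-trimethoxybenzyl)oxolan-2-one | COc1cc(C[C@H]2COC(=O)C2)cc(OC)c1OC
F4 | step 2 | (3R,4R)-3,4-bis(3,4,5-trimethoxybenzyl)oxolan-2-one | COc1cc(C[C@H]2COC(=O)[C@@H]2Cc2cc(OC)c(OC)c(OC)c2)cc(OC)c1OC
F5 | step 2 | (3R,4R)-3,4-bis(4-hydroxy-3,5-dimethoxybenzyl)oxolan-2-one | COc1cc(C[C@H]2COC(=O)[C@@H]2Cc2cc(OC)c(O)c(OC)c2)cc(OC)c1O
F6 | step 3 | 4-(benzyloxy)-3,5-dimethoxybenzaldehyde | COc1cc(C=O)cc(OC)c1OCc1ccccc1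
F7 | step 3 | 3-[4-(benzyloxy)-3,5-dimethoxyphenyl]propanoic acid | COc1cc(CCC(=O)O)cc(OC)c1OCc1ccccc1
F8 | step 3 | (4S)-3-{3-[4-(benzyloxy)-3,5-dimethoxyphenyl]propanoyl}-4-isopropyl-1,3-oxazolidin-2-one | COc1cc(CCC(=O)N2[C@@H](C(C)C)COC2=O)cc(OC)c1OCc1ccccc1
F9 | step 3 | (4S,4'S)-3,3'-{(2R,3R)-2,3-bis[4-(benzyloxy)-3,5-dimethoxybenzyl]butanedioyl}bis(4-isopropyl-1,3-oxazolidin-2-one) | COc1cc(C[C@@H](C(=O)N2[C@@H](C(C)C)COC2=O)[C@H](C(=O)N2[C@@H](C(C)C)COC2=O)Cc2cc(OC)c(OCc3ccccc3)c(OC)c2)cc(OC)c1OCc1ccccc1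
F10 | step 4 | (2R,3R)-2,3-bis(4-hydroxy-3,5-dimethoxybenzyl)butanedioic acid | COc1cc(C[C@@H](C(=O)O)[C@H](C(=O)O)Cc2cc(OC)c(O)c(OC)c2)cc(OC)c1O
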